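The runs were generated by integration for an exercise; noise was put on by code.

In a closed, stirred vessel held at one temperature, enzyme turns starting material into target beside second substrate, capture agent and protic impurity. In both earlier runs the target peak stops rising while starting material stays.

in all of them: starting material 0.19 M
- Tuesday's: second substrate 0.19 M; capture agent 9.5 mM; protic impurity 0.057 M; enzyme 38 µM; the very flask that is asked about, followed so far
- Thursday's: second substrate 0.19 M; capture agent 9.5 mM; protic impurity 0.057 M; enzyme 76 µM; run made earlier
- flask: second substrate 0.190 M; capture agent 9.50 mM; protic impurity 0.0570 M; enzyme 38 µM; time 8.0 d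

| run | time / h | target / % | starting material / % |
|---|---|---|---|
| Tuesday's | 10.0 | 24.0 | 57.1 |
| Tuesday's | 20.0 | 26.0 | 49.5 |
| Tuesday's | 30.0 | 23.8 | 49.6 |
| Tuesday's | 60.0 | 23.9 | 48.0 |
| Tuesday's | 120 | 23.4 | 45.7 |
| Thursday's | 0.333 | 27.1 | 73.4 |
| Thursday's | 1.00 | 35.8 | 57.5 |
| Thursday's | 2.00 | 40.0 | 54.0 |
| Thursday's | 3.00 | 41.7 | 51.9 |
| Thursday's | 4.00 | 41.8 | 50.7 |

(each reading ± 1 percentage point)

- maple: at 8.0 d add enzyme, 100% of the amount charged, then wait 4.0 d
- cedar: at 8.0 d take out 90% of the target then present, then wait 4.0 d
- larch: change nothing and wait 4.0 d more
- birch: at 8.0 d add starting material, 50.0% of the amount charged, then wait 4.0 d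

- target, in percent of the starting material first charged, at 8.0 d
- the remedy with the largest gain of target, or "none" below 2 percentage points (maple / cedar / larch / birch / none)
- target present, with what was taken out counted in, in percent of the starting material first charged, after maple
- target present, with what was taken out counted in, in percent of the starting material first charged, after larch

- target that was removed still counts
- additions bring no volume worth counting

Follow one enzyme molecule: at each fork it either makes another target or is lost, and we assume the odds of target go with the starting material beside it. So we divide the target P made per enzyme charged by the mean fraction of starting material while it worked, taken between the full charge and what P leaves, side loss ignored. Tuesday's plateau of 24.2% gives 1380. Thursday's 41.8%, with 76 µM enzyme against 38 µM, gives 1320. Their mean, 1350, is the lifetime output w, target molecules per enzyme molecule at full starting material, with second substrate and capture agent as charged: a total turnover number scaled by starting material.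

In the flask, Tuesday's target readings stay near that plateau from 10.0 h to 120 h while starting material falls to 45.7%, so we take 24.2% for now and expect nothing from larch, cedar or birch. Maple's dose, worth 0.270 of target per unit fraction, meets that 45.7%. If the level held, target would reach 36.5%; if it stood throughout at the level after that gain, 33.2%. Letting it fall as the enzyme works gives a gain of 11 percentage points, so 35.1%.

The forecast gives 23.8% now, maple as best, 33.5% after maple and 23.7% after larch, reasoning “The enzyme has died, after a limited output”. Its maple figure lies inside our bracket, lower than our own.

The flask gives 24.1% at 8.0 d, maple as best with a gain of 10 points against our 11 points, cedar and birch 0 points, then 34.1% after maple and 24.1% after larch.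

    second substrate + enzyme ⇌ complex B (K = 1.80 M⁻¹, k = 48.0 M⁻¹ s⁻¹)
    starting material + enzyme ⇌ complex A (K = 15.0 M⁻¹, k = 20.0 M⁻¹ s⁻¹)
    capture agent + complex B → trapped intermediate (k = 0.480 M⁻¹ s⁻¹)
    starting material + protic impurity → quenched substrate (k = 2.10 × 10⁻⁴ M⁻¹ s⁻¹)
    complex A ⇌ enzyme + target (K = 0.290 M, k = 1.90 s⁻¹)
    complex B → enzyme + second product (k = 0.250 s⁻¹)

The midpoint of the target step's turnover comes at 0.266 h, while starting material's half-life against protic impurity, charges held, is 16 h. By 192 h quenched substrate stands at 30.0% and the catalyst at 100% as trapped intermediate. The answer for now moves 5 points from the flask's with enzyme at 29.0 µM or with second substrate at 0.150 M, and there the forecast's 23.8% would stand about that far off. In a neighbour flask with second substrate at 0.11 M, taking the loss through complex B as proportional to second substrate lifts w to 2330, its dose to 0.466, and target to 37.8%; computed, 36.7%.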